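The route rests on the C4a–C5 bond of ring A of unit 1 (the apigenin half; unit 2 is the 8-linked, 3'''-methoxylated half, double and triple primes). Ring A of unit 1 (C4a, C5, C6, C7, C8, C8a) is a symmetric phloroglucinol with free oxygens on C5 and C7, so it can be folded from an unprotected polycarbonyl chain. In one operation Mg(OMe)2 opens a 4-hydroxy-2-pyranone and the C4a enolate closes onto the freed ester carbon C5, giving the acylphloroglucinol 1,3-diketone. The precursor is a 6-(4-aryl-2,4-dioxobutyl)-4-hydroxy-2-pyranone whose aryl group is the complete tetra-O-benzyl unit 2 biaryl flavone, joined by Suzuki coupling.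

Key step: step 10

Remark: the C3'–C8'' biaryl axis is taken as freely rotating (the target carries no stereodescriptor), polycarbonyl compounds are drawn as single tautomers, and LiN(i-Pr)2 is used as a commercial solution.

Abbreviation: Fl = 5,7-bis(benzyloxy)-2-[4-(benzyloxy)-3-methoxyphenyl]-4-oxo-4H-chromen-8-yl (the protected unit 2 flavone, bonded through C8'').

Step 1
Reactants: 1 2',4',6'-trihydroxyacetophenone
Product: 2 1-[2,4-bis(benzyloxy)-6-hydroxyphenyl]ethan-1-one
Conditions: BnBr (2.1 equiv), K2CO3, DMF, rt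
Reagents that add atoms: benzyl bromide, BrCc1ccccc1
Why: Williamson etherification should alkylate the para hydroxyl and one ortho hydroxyl, while the last ortho hydroxyl stays free because it is hydrogen-bonded to the acetyl carbonyl.

Step 2
Reactants: 2 1-[2,4-bis(benzyloxy)-6-hydroxyphenyl]ethan-1-one
Product: 3 1-[4,6-bis(benzyloxy)-2-hydroxy-3-iodophenyl]ethan-1-one
Conditions: NIS (1.05 equiv), CF3CO2H (cat.), MeCN, 0 °C to rt
Reagents that add atoms: N-iodosuccinimide, O=C1CCC(=O)N1I
Why: Electrophilic aromatic iodination should take place at C3, which is ortho to the free phenol and to the 4-benzyloxy group and para to the 6-benzyloxy group, the site at which 2-hydroxy-4,6-dialkoxyacetophenones are halogenated.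

Step 3
Reactants: 3 1-[4,6-bis(benzyloxy)-2-hydroxy-3-iodophenyl]ethan-1-one; 4 4-(benzyloxy)-3-methoxybenzaldehyde
Product: 5 (E)-1-[4,6-bis(benzyloxy)-2-hydroxy-3-iodophenyl]-3-[4-(benzyloxy)-3-methoxyphenyl]prop-2-en-1-one
Conditions: KOH (50% aq.), EtOH/THF, rt
Reagents that add atoms: none
Why: Claisen–Schmidt condensation with a non-enolizable aldehyde, followed by dehydration of the aldol, should give the conjugated E-enone, and the aryl iodide and benzyl ethers are inert to hydroxide at room temperature.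

Step 4
Reactants: 5 (E)-1-[4,6-bis(benzyloxy)-2-hydroxy-3-iodophenyl]-3-[4-(benzyloxy)-3-methoxyphenyl]prop-2-en-1-one
Product: 6 5,7-bis(benzyloxy)-2-[4-(benzyloxy)-3-methoxyphenyl]-8-iodo-4H-chromen-4-one
Conditions: I2 (0.1 equiv), DMSO, 130 °C
Reagents that add atoms: none
Why: Iodine-catalysed oxidative cyclization of a 2'-hydroxychalcone (oxa-Michael closure, then dehydrogenation with DMSO as the terminal oxidant) should give the flavone, and because the only free phenol lies next to the iodide the halogen ends up at C8''.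

Step 5
Reactants: 7 methyl 4-hydroxy-3-iodobenzoate
Product: 8 methyl 4-(benzyloxy)-3-iodobenzoate
Conditions: BnBr, K2CO3, DMF, rt
Reagents that add atoms: benzyl bromide, BrCc1ccccc1
Why: Williamson etherification of an acidic para-acyl phenol is straightforward and leaves the methyl ester and the aryl iodide untouched.

Step 6
Reactants: 8 methyl 4-(benzyloxy)-3-iodobenzoate
Product: 9 methyl 4-(benzyloxy)-3-(4,4,5,5-tetramethyl-1,3,2-dioxaborolan-2-yl)benzoate
Conditions: B2pin2, Pd(dppf)Cl2 (cat.), KOAc, 1,4-dioxane, 90 °C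
Reagents that add atoms: bis(pinacolato)diboron, CC1(C)OB(B2OC(C)(C)C(C)(C)O2)OC1(C)C
Why: Miyaura borylation of an aryl iodide with the weak base KOAc should give the pinacol boronate without homocoupling and without touching the methyl ester.

Step 7
Reactants: 6 5,7-bis(benzyloxy)-2-[4-(benzyloxy)-3-methoxyphenyl]-8-iodo-4H-chromen-4-one; 9 methyl 4-(benzyloxy)-3-(4,4,5,5-tetramethyl-1,3,2-dioxaborolan-2-yl)benzoate
Product: 10 methyl 4-(benzyloxy)-3-Fl-benzoate
Conditions: Pd(OAc)2 (cat.), SPhos, K3PO4, toluene/H2O, 90 °C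
Reagents that add atoms: none
Why: Suzuki–Miyaura coupling with the bulky, electron-rich biarylphosphine SPhos should allow oxidative addition at the di-ortho-substituted iodide and reductive elimination to the tri-ortho-substituted C3'–C8'' biaryl, while K3PO4 in a two-phase medium spares the methyl ester.

Step 8
Reactants: 11 triacetic acid lactone (4-hydroxy-6-methyl-2H-pyran-2-one)
Product: 12 4-hydroxy-6-(2-oxopropyl)-2H-pyran-2-one
Conditions: LiN(i-Pr)2 (2.1 equiv), THF, −78 to 0 °C; CH3C(O)N(OMe)Me, −78 °C to rt; aq. HCl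
Reagents that add atoms: N-methoxy-N-methylacetamide, CC(=O)N(C)OC
Why: Acylation of the pyranone dianion at its C6 methyl carbanion (polyanion Claisen acylation) should work because the N-methoxy-N-methylamide forms a stable chelated tetrahedral adduct, so the ketone is released only on work-up and is neither attacked twice nor able to quench the dianion.

Step 9
Reactants: 12 4-hydroxy-6-(2-oxopropyl)-2H-pyran-2-one (as its trianion, 3 equiv); 10 methyl 4-(benzyloxy)-3-Fl-benzoate
Product: 13 6-{4-[4-(benzyloxy)-3-Fl-phenyl]-2,4-dioxobutyl}-4-hydroxy-2H-pyran-2-one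
Conditions: 12, LiN(i-Pr)2 (9 equiv), THF, −78 to 0 °C; then 10 in THF, −78 °C to rt; aq. HCl, 0 °C
Reagents that add atoms: none
Why: Claisen acylation of a polycarbonyl trianion occurs at its most basic terminal carbanion; the non-enolizable benzoate 10 is the limiting reagent, the trianion is in excess because the product is deprotonated as it forms, and the cross-conjugated C4'' carbonyl of unit 2, shielded by the 5''-benzyloxy group, should be a poorer acceptor than the ester.

Step 10
Reactants: 13 6-{4-[4-(benzyloxy)-3-Fl-phenyl]-2,4-dioxobutyl}-4-hydroxy-2H-pyran-2-one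
Product: 15 1-[4-(benzyloxy)-3-Fl-phenyl]-3-(2,4,6-trihydroxyphenyl)propane-1,3-dione, via methyl 9-aryl-3,5,7,9-tetraoxononanoate 14 (not isolated)
Conditions: Mg(OMe)2 (8 equiv), MeOH/THF, reflux; then cold 1 M HCl
Reagents that add atoms: none
Why: Methoxide from Mg(OMe)2 adds to the lactone carbonyl (the future C5) and opens the pyranone to the methyl tetraoxo ester 14, whose 1,3-dicarbonyl units are held as magnesium chelates. The chelated enolate carbon C4a, lying between the C4 and C8a carbonyls, attacks the ester carbonyl C5, methoxide leaves, and the cyclohexane-1,3,5-trione tautomerizes to the aromatic phloroglucinol, which makes formation of the C4a–C5 bond irreversible. The closest known reaction type is the intramolecular Claisen (Dieckmann-type) cyclization of 3,5,7-triketo esters and of their 4-hydroxy-2-pyranone lactones to acylphloroglucinols with Mg(OMe)2, the folding mode of chalcone synthase. Ring A of unit 1 closes in the 6-exo-trig mode and no stereocenter is created. The step needs Claisen folding in preference to the aldol modes in which a methylene attacks a ketone carbonyl; the ester, set free only in the flask, is the one acceptor that can expel a leaving group, magnesium chelation ties up the ketone carbonyls as enolates, and aromatization drains the Claisen product from the equilibria. Unit 2 has no ester and no acidic C–H, sits far from the reacting chain, and its benzyl and methyl ethers are inert to Mg(OMe)2, while the new ring is symmetric so that its phenols need no protection.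

Step 11
Reactants: 15 1-[4-(benzyloxy)-3-Fl-phenyl]-3-(2,4,6-trihydroxyphenyl)propane-1,3-dione
Product: 16 2-[4-(benzyloxy)-3-Fl-phenyl]-5,7-dihydroxy-4H-chromen-4-one
Conditions: H2SO4 (cat.), AcOH, 60 °C
Reagents that add atoms: none
Why: Acid-catalysed cyclodehydration of a 1-(2-hydroxyaryl)-1,3-diketone (the closing step of the Baker–Venkataraman flavone synthesis) should give the pyranone of unit 1, either ortho hydroxyl of the symmetric ring leading to the same 5,7-dihydroxyflavone, and the mild catalytic acid should leave the benzyl ethers in place.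

Step 12
Reactants: 16 2-[4-(benzyloxy)-3-Fl-phenyl]-5,7-dihydroxy-4H-chromen-4-one
Product: 17 8-[5-(5,7-dihydroxy-4-oxo-4H-chromen-2-yl)-2-hydroxyphenyl]-5,7-dihydroxy-2-(4-hydroxy-3-methoxyphenyl)-4H-chromen-4-one (target)
Conditions: H2 (1 atm), Pd/C (10% palladium on carbon), THF/MeOH, rt
Reagents that add atoms: none
Why: Catalytic hydrogenolysis should cleave the four aryl benzyl ethers, while the C3''' methyl ether and the two flavone enones are not reduced at 1 atm and room temperature.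

Compound list
1 | 2',4',6'-trihydroxyacetophenone | CC(=O)c1c(O)cc(O)cc1O | starting material
2 | 1-[2,4-bis(benzyloxy)-6-hydroxyphenyl]ethan-1-one | CC(=O)c1c(O)cc(OCc2ccccc2)cc1OCc1ccccc1 | intermediate
3 | 1-[4,6-bis(benzyloxy)-2-hydroxy-3-iodophenyl]ethan-1-one | CC(=O)c1c(O)c(I)c(OCc2ccccc2)cc1OCc1ccccc1 | intermediate
4 | 4-(benzyloxy)-3-methoxybenzaldehyde | COc1cc(C=O)ccc1OCc1ccccc1 | starting material
5 | (E)-1-[4,6-bis(benzyloxy)-2-hydroxy-3-iodophenyl]-3-[4-(benzyloxy)-3-methoxyphenyl]prop-2-en-1-one | COc1cc(/C=C/C(=O)c2c(O)c(I)c(OCc3ccccc3)cc2OCc2ccccc2)ccc1OCc1ccccc1 | intermediate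
6 | 5,7-bis(benzyloxy)-2-[4-(benzyloxy)-3-methoxyphenyl]-8-iodo-4H-chromen-4-one | COc1cc(-c2cc(=O)c3c(OCc4ccccc4)cc(OCc4ccccc4)c(I)c3o2)ccc1OCc1ccccc1 | intermediate
7 | methyl 4-hydroxy-3-iodobenzoate | COC(=O)c1ccc(O)c(I)c1 | starting material
8 | methyl 4-(benzyloxy)-3-iodobenzoate | COC(=O)c1ccc(OCc2ccccc2)c(I)c1 | intermediate
9 | methyl 4-(benzyloxy)-3-(4,4,5,5-tetramethyl-1,3,2-dioxaborolan-2-yl)benzoate | COC(=O)c1ccc(OCc2ccccc2)c(B2OC(C)(C)C(C)(C)O2)c1 | intermediate
10 | methyl 4-(benzyloxy)-3-{5,7-bis(benzyloxy)-2-[4-(benzyloxy)-3-methoxyphenyl]-4-oxo-4H-chromen-8-yl}benzoate | COC(=O)c1ccc(OCc2ccccc2)c(-c2c(OCc3ccccc3)cc(OCc3ccccc3)c3c(=O)cc(-c4ccc(OCc5ccccc5)c(OC)c4)oc23)c1 | intermediate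
11 | triacetic acid lactone (4-hydroxy-6-methyl-2H-pyran-2-one) | Cc1cc(O)cc(=O)o1 | starting material
12 | 4-hydroxy-6-(2-oxopropyl)-2H-pyran-2-one | CC(=O)Cc1cc(O)cc(=O)o1 | intermediate
13 | 6-{4-[4-(benzyloxy)-3-Fl-phenyl]-2,4-dioxobutyl}-4-hydroxy-2H-pyran-2-one | O=C(CC(=O)Cc1cc(O)cc(=O)o1)c1ccc(OCc2ccccc2)c(-c2c(OCc3ccccc3)cc(OCc3ccccc3)c3c(=O)cc(-c4ccc(OCc5ccccc5)c(OC)c4)oc23)c1 | intermediate
14 | methyl 9-[4-(benzyloxy)-3-Fl-phenyl]-3,5,7,9-tetraoxononanoate | COC(=O)CC(=O)CC(=O)CC(=O)CC(=O)c1ccc(OCc2ccccc2)c(-c2c(OCc3ccccc3)cc(OCc3ccccc3)c3c(=O)cc(-c4ccc(OCc5ccccc5)c(OC)c4)oc23)c1 | intermediate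
15 | 1-[4-(benzyloxy)-3-Fl-phenyl]-3-(2,4,6-trihydroxyphenyl)propane-1,3-dione | O=C(CC(=O)c1c(O)cc(O)cc1O)c1ccc(OCc2ccccc2)c(-c2c(OCc3ccccc3)cc(OCc3ccccc3)c3c(=O)cc(-c4ccc(OCc5ccccc5)c(OC)c4)oc23)c1 | intermediate
16 | 5,7-bis(benzyloxy)-2-[4-(benzyloxy)-3-methoxyphenyl]-8-[2-(benzyloxy)-5-(5,7-dihydroxy-4-oxo-4H-chromen-2-yl)phenyl]-4H-chromen-4-one | COc1cc(-c2cc(=O)c3c(OCc4ccccc4)cc(OCc4ccccc4)c(-c4cc(-c5cc(=O)c6c(O)cc(O)cc6o5)ccc4OCc4ccccc4)c3o2)ccc1OCc1ccccc1 | intermediate
17 | 8-[5-(5,7-dihydroxy-4-oxo-4H-chromen-2-yl)-2-hydroxyphenyl]-5,7-dihydroxy-2-(4-hydroxy-3-methoxyphenyl)-4H-chromen-4-one | COc1cc(-c2cc(=O)c3c(O)cc(O)c(-c4cc(-c5cc(=O)c6c(O)cc(O)cc6o5)ccc4O)c3o2)ccc1O | target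

Total step count: 12.
Longest linear sequence: 9 steps (steps 1, 2, 3, 4, 7, 9, 10, 11, 12, from compound 1).

Steps most likely to fail

Step 10. The opened tetraoxo chain may fold in an aldol mode, with a methylene attacking a ketone carbonyl, or the pyranone may react without opening, so that resorcinol- or coumarin-type isomers form in place of ring A of unit 1. The fallback sets out from 10 and 2 and comes back to the route at 17. The lithium dianion of 2 (LiN(SiMe3)2, THF, −78 °C to rt) undergoes crossed Claisen condensation with the methyl ester 10 to give 1-[2,4-bis(benzyloxy)-6-hydroxyphenyl]-3-[4-(benzyloxy)-3-Fl-phenyl]propane-1,3-dione F1. Cyclodehydration with catalytic H2SO4 in AcOH gives the hexa-O-benzyl biflavone 5,7-bis(benzyloxy)-2-[4-(benzyloxy)-3-Fl-phenyl]-4H-chromen-4-one F2. Hydrogenolysis over Pd/C removes all six benzyl ethers and gives 17.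

Step 9. Proton transfer from the more acidic product to unreacted trianion, or addition of the trianion to C2'' or C4'' of the unit 2 flavone, may consume the advanced ester. The fallback sets out from 12, 8 and 6 and comes back at 13, so that the strongly basic step meets only a simple benzoate. The trianion of 12 is acylated with 8 to give 6-[4-(4-benzyloxy-3-iodophenyl)-2,4-dioxobutyl]-4-hydroxy-2H-pyran-2-one F3. Iodide 6 is converted by Miyaura borylation (B2pin2, Pd(dppf)Cl2, KOAc, dioxane) into 5,7-bis(benzyloxy)-2-[4-(benzyloxy)-3-methoxyphenyl]-8-(4,4,5,5-tetramethyl-1,3,2-dioxaborolan-2-yl)-4H-chromen-4-one F4. Suzuki–Miyaura coupling of F3 with F4 (Pd(OAc)2, SPhos, K3PO4, dioxane, moderate temperature) then gives 13.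

Step 7. Slow transmetalation and reductive elimination at the tri-ortho-substituted axis may let protodeboronation of the boronate and saponification of the ester overtake the coupling. The fallback sets out from 3, 9 and 4 and comes back at 10, forming the biaryl before the pyranone ring of unit 2 exists. Suzuki–Miyaura coupling of 3 with 9 gives methyl 3-[3-acetyl-4,6-bis(benzyloxy)-2-hydroxyphenyl]-4-(benzyloxy)benzoate F5. Claisen–Schmidt condensation of F5 with 4 (KOH, EtOH), in which the ester is saponified at the same time, gives the chalcone acid 4-(benzyloxy)-3-{4,6-bis(benzyloxy)-3-[(E)-3-(4-benzyloxy-3-methoxyphenyl)prop-2-enoyl]-2-hydroxyphenyl}benzoic acid F6. Oxidative cyclization (I2, DMSO) gives the flavone acid 4-(benzyloxy)-3-Fl-benzoic acid F7. Esterification (MeI, K2CO3, DMF) then returns 10.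

Further compounds
F1 | step 10 | 1-[2,4-bis(benzyloxy)-6-hydroxyphenyl]-3-[4-(benzyloxy)-3-Fl-phenyl]propane-1,3-dione | O=C(CC(=O)c1c(O)cc(OCc2ccccc2)cc1OCc1ccccc1)c1ccc(OCc2ccccc2)c(-c2c(OCc3ccccc3)cc(OCc3ccccc3)c3c(=O)cc(-c4ccc(OCc5ccccc5)c(OC)c4)oc23)c1
F2 | step 10 | 5,7-bis(benzyloxy)-2-[4-(benzyloxy)-3-Fl-phenyl]-4H-chromen-4-one | COc1cc(-c2cc(=O)c3c(OCc4ccccc4)cc(OCc4ccccc4)c(-c4cc(-c5cc(=O)c6c(OCc7ccccc7)cc(OCc7ccccc7)cc6o5)ccc4OCc4ccccc4)c3o2)ccc1OCc1ccccc1
F3 | step 9 | 6-[4-(4-benzyloxy-3-iodophenyl)-2,4-dioxobutyl]-4-hydroxy-2H-pyran-2-one | O=C(CC(=O)Cc1cc(O)cc(=O)o1)c1ccc(OCc2ccccc2)c(I)c1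
F4 | step 9 | 5,7-bis(benzyloxy)-2-[4-(benzyloxy)-3-methoxyphenyl]-8-(4,4,5,5-tetramethyl-1,3,2-dioxaborolan-2-yl)-4H-chromen-4-one | COc1cc(-c2cc(=O)c3c(OCc4ccccc4)cc(OCc4ccccc4)c(B4OC(C)(C)C(C)(C)O4)c3o2)ccc1OCc1ccccc1
F5 | step 7 | methyl 3-[3-acetyl-4,6-bis(benzyloxy)-2-hydroxyphenyl]-4-(benzyloxy)benzoate | COC(=O)c1ccc(OCc2ccccc2)c(-c2c(O)c(C(C)=O)c(OCc3ccccc3)cc2OCc2ccccc2)c1
F6 | step 7 | 4-(benzyloxy)-3-{4,6-bis(benzyloxy)-3-[(E)-3-(4-benzyloxy-3-methoxyphenyl)prop-2-enoyl]-2-hydroxyphenyl}benzoic acid | COc1cc(/C=C/C(=O)c2c(O)c(-c3cc(C(=O)O)ccc3OCc3ccccc3)c(OCc3ccccc3)cc2OCc2ccccc2)ccc1OCc1ccccc1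
F7 | step 7 | 4-(benzyloxy)-3-Fl-benzoic acid | OC(=O)c1ccc(OCc2ccccc2)c(-c2c(OCc3ccccc3)cc(OCc3ccccc3)c3c(=O)cc(-c4ccc(OCc5ccccc5)c(OC)c4)oc23)c1
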